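**Retrosynthetic overview**
- The target comes from O‑acetylation of the corresponding 1,7‑diol, which comes from an anti, Markovnikov bromochlorination of the ring B olefin of a spiro[5.5]undecene diol.
- Ring B is formed last, by ring‑closing metathesis of an allyl and a 2‑methylallyl arm on a monocyclic diol.
- Ring A is formed first, in one bromonium‑triggered cyclization of a Z tetrasubstituted triene that sets the spiro carbon, the ring A C–Br and the tertiary C–O; the substrate's own carbamate ends the cyclization.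
- Key C–C bond: an enantioenriched α‑lithiated O‑allyl carbamate (a carbinol carbon used as a carbanion) is alkylated with 3‑bromo‑2‑methylprop‑1‑ene; this sets the one reagent‑controlled stereocentre, from which the other five are relayed.
- The Z tetrasubstituted olefin comes from the Z enol triflate of ethyl 2‑acetylpent‑4‑enoate and a homoprenyl Grignard reagent, then reduction and carbamoylation.

Assumption: ethyl 2‑acetylpent‑4‑enoate, 5‑bromo‑2‑methylpent‑2‑ene and 3‑bromo‑2‑methylprop‑1‑ene are taken as the commercial starting materials.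
Assumption: (−)‑sparteine is taken to give the 1S lithio compound and the allylic bromide to react with inversion; if the sense is opposite, the (+)‑sparteine surrogate is used instead.
Spiro locants used below: C1 = ring B carbinol carbon next to the spiro atom, C3 = ring B C–CH3, C4 and C5 follow, C6 = spiro carbon, C7 = ring A tertiary carbinol, C10 = ring A CHBr, C11 = C(CH3)2.

**Step 1**
Reactants: 1 ethyl 2‑acetylpent‑4‑enoate
Product: 2 ethyl (2Z)‑2‑(prop‑2‑en‑1‑yl)‑3‑{[(trifluoromethyl)sulfonyl]oxy}but‑2‑enoate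
Conditions: Tf2O, LiOH (aq), toluene, 5 °C
Reagents that add atoms: trifluoromethanesulfonic anhydride, FC(F)(F)S(=O)(=O)OS(=O)(=O)C(F)(F)F
Why: Chelation‑controlled enol triflation of a β‑keto ester (lithium bridges the enolate and ester oxygens) gives the Z enol triflate, which places CH3 cis to the allyl arm, the olefin geometry that later defines the spiro centre.

**Step 2**
Reactants: 2 ethyl (2Z)‑2‑(prop‑2‑en‑1‑yl)‑3‑{[(trifluoromethyl)sulfonyl]oxy}but‑2‑enoate; 3 5‑bromo‑2‑methylpent‑2‑ene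
Product: 5 ethyl (2Z)‑3,7‑dimethyl‑2‑(prop‑2‑en‑1‑yl)octa‑2,6‑dienoate, via (4‑methylpent‑3‑en‑1‑yl)magnesium bromide 4 (not isolated)
Conditions: 3, Mg, THF, 23 °C; then 2, Fe(acac)3 (5 mol %), THF–NMP, −30 °C
Reagents that add atoms: none
Why: Iron‑catalysed cross‑coupling of an alkyl Grignard reagent with an enol triflate replaces OTf by the homoprenyl chain with retention of olefin geometry and leaves the ester untouched, giving the Z tetrasubstituted enoate.

**Step 3**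
Reactants: 5 ethyl (2Z)‑3,7‑dimethyl‑2‑(prop‑2‑en‑1‑yl)octa‑2,6‑dienoate
Product: 6 (2Z)‑3,7‑dimethyl‑2‑(prop‑2‑en‑1‑yl)octa‑2,6‑dien‑1‑ol
Conditions: i‑Bu2AlH (2.2 equiv), CH2Cl2, −78 → 0 °C
Reagents that add atoms: none
Why: 1,2‑Reduction of the α,β‑unsaturated ester by the aluminium hydride gives the allylic alcohol; no stereocentre is made and the olefin geometry is kept.

**Step 4**
Reactants: 6 (2Z)‑3,7‑dimethyl‑2‑(prop‑2‑en‑1‑yl)octa‑2,6‑dien‑1‑ol
Product: 7 (2Z)‑3,7‑dimethyl‑2‑(prop‑2‑en‑1‑yl)octa‑2,6‑dien‑1‑yl N,N‑di(propan‑2‑yl)carbamate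
Conditions: i‑Pr2NCOCl, Et3N, DMAP (cat.), CH2Cl2, 40 °C
Reagents that add atoms: N,N‑diisopropylcarbamoyl chloride, CC(C)N(C(C)C)C(Cl)=O
Why: O‑Carbamoylation installs the group that directs α‑lithiation in step 5 and serves as the internal oxygen nucleophile in step 6.

**Step 5 (key step)**
Reactants: 7 (2Z)‑3,7‑dimethyl‑2‑(prop‑2‑en‑1‑yl)octa‑2,6‑dien‑1‑yl N,N‑di(propan‑2‑yl)carbamate; 8 3‑bromo‑2‑methylprop‑1‑ene
Product: 10 (4R,5Z)‑2,6,10‑trimethyl‑5‑(prop‑2‑en‑1‑yl)undeca‑1,5,9‑trien‑4‑yl N,N‑di(propan‑2‑yl)carbamate, via sparteine‑bound (1S)‑1‑lithio carbamate 9 (not isolated)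
Conditions: s‑BuLi, (−)‑sparteine, toluene, −78 °C; then 8, −78 → −40 °C
Reagents that add atoms: none
Why: Hoppe‑type asymmetric α‑lithiation of an O‑allyl carbamate gives the chelated 1S α‑oxy‑allyl‑lithium 9, in which the carbinol carbon (by nature an acceptor) is a carbanion, and its alkylation by the allylic bromide (also an acceptor) at the α‑carbon (the γ‑carbon is fully substituted) with inversion forms the C4–C3 bond and sets C4 as R.

**Step 6**
Reactants: 10 (4R,5Z)‑2,6,10‑trimethyl‑5‑(prop‑2‑en‑1‑yl)undeca‑1,5,9‑trien‑4‑yl N,N‑di(propan‑2‑yl)carbamate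
Product: 13 (1R,2R,4R)‑4‑bromo‑2‑[(1R)‑1‑hydroxy‑3‑methylbut‑3‑en‑1‑yl]‑1,3,3‑trimethyl‑2‑(prop‑2‑en‑1‑yl)cyclohexan‑1‑ol, via bicyclic iminium carbonate salt 11 (not isolated), via bicyclic carbonate 12 (not isolated)
Conditions: NBS, morpholine (cat.), HFIP, 0 °C; H2O; then K2CO3 (0.5 equiv), MeOH, 23 °C
Reagents that add atoms: N‑bromosuccinimide, BrN1C(=O)CCC1=O
Why: Biomimetic bromonium‑induced cation–olefin cyclization with neighbouring‑group termination, in which Br+ adds reversibly to the unhindered 9,10‑olefin and the Z tetrasubstituted olefin attacks the tertiary terminus through a chair with Br equatorial and the carbamate‑bearing carbon axial (it is cis to the tether), on the face anti to the allylic C–O bond (H in plane by allylic 1,3‑strain), while the carbamate carbonyl oxygen captures the tertiary cation anti to the new C–C bond, so the quaternary carbon, the C–Br and the tertiary C–O are all set relative to C4; hydrolysis of 11 and methanolysis of 12 free the diol.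

**Step 7**
Reactants: 13 (1R,2R,4R)‑4‑bromo‑2‑[(1R)‑1‑hydroxy‑3‑methylbut‑3‑en‑1‑yl]‑1,3,3‑trimethyl‑2‑(prop‑2‑en‑1‑yl)cyclohexan‑1‑ol
Product: 14 (1R,6R,7R,10R)‑10‑bromo‑3,7,11,11‑tetramethylspiro[5.5]undec‑3‑ene‑1,7‑diol
Conditions: second‑generation Grubbs catalyst (3 mol %), CH2Cl2, 40 °C
Reagents that add atoms: none
Why: Ring‑closing olefin metathesis of the allyl and 2‑methylallyl arms closes ring B as the trisubstituted cyclohexene with the double bond at C3–C4; no stereocentre is touched.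

**Step 8**
Reactants: 14 (1R,6R,7R,10R)‑10‑bromo‑3,7,11,11‑tetramethylspiro[5.5]undec‑3‑ene‑1,7‑diol
Product: 16 (1R,3S,4S,6R,7R,10R)‑4,10‑dibromo‑3‑chloro‑3,7,11,11‑tetramethylspiro[5.5]undecane‑1,7‑diol, via chlorotitanium diolate 15 (not isolated)
Conditions: ClTi(Oi‑Pr)3 (1.2 equiv), CH2Cl2–hexanes, 23 °C; then NBS, −20 °C
Reagents that add atoms: chlorotitanium triisopropoxide, CC(C)O[Ti](Cl)(OC(C)C)OC(C)C; N‑bromosuccinimide, BrN1C(=O)CCC1=O
Why: Proposed new method: ClTi(Oi‑Pr)3 turns the 1,7‑diol into the six‑membered chlorotitanium diolate 15, which masks the tertiary oxygen (no cineole‑type bromo ether), holds ring B in the half‑chair with the C1 oxygen axial and delivers chloride from titanium to the tertiary C3 on the face of that oxygen while NBS supplies Br+ to the opposite face at C4 (anti, Markovnikov, diaxial opening), giving 3S,4S; the closest known reaction is the titanium‑alkoxide‑directed bromochlorination of allylic alcohols with NBS and ClTi(Oi‑Pr)3.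

**Step 9**
Reactants: 16 (1R,3S,4S,6R,7R,10R)‑4,10‑dibromo‑3‑chloro‑3,7,11,11‑tetramethylspiro[5.5]undecane‑1,7‑diol
Product: 17 (1R,3S,4S,6R,7R,10R)‑4,10‑dibromo‑3‑chloro‑7‑hydroxy‑3,7,11,11‑tetramethylspiro[5.5]undecan‑1‑yl acetate
Conditions: Ac2O, pyridine, DMAP (cat.), CH2Cl2, 0 → 23 °C
Reagents that add atoms: acetic anhydride, CC(=O)OC(C)=O
Why: DMAP‑catalysed acylation takes the secondary C1 hydroxyl and leaves the hindered tertiary C7 hydroxyl free, with retention at C1.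

**Compound list**
1 | ethyl 2‑acetylpent‑4‑enoate | CCOC(=O)C(CC=C)C(C)=O | starting material
2 | ethyl (2Z)‑2‑(prop‑2‑en‑1‑yl)‑3‑{[(trifluoromethyl)sulfonyl]oxy}but‑2‑enoate | CCOC(=O)/C(CC=C)=C(/C)OS(=O)(=O)C(F)(F)F | intermediate
3 | 5‑bromo‑2‑methylpent‑2‑ene | CC(C)=CCCBr | starting material
4 | (4‑methylpent‑3‑en‑1‑yl)magnesium bromide | CC(C)=CCC[Mg]Br | intermediate
5 | ethyl (2Z)‑3,7‑dimethyl‑2‑(prop‑2‑en‑1‑yl)octa‑2,6‑dienoate | CCOC(=O)/C(CC=C)=C(/C)CCC=C(C)C | intermediate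
6 | (2Z)‑3,7‑dimethyl‑2‑(prop‑2‑en‑1‑yl)octa‑2,6‑dien‑1‑ol | OC/C(CC=C)=C(/C)CCC=C(C)C | intermediate
7 | (2Z)‑3,7‑dimethyl‑2‑(prop‑2‑en‑1‑yl)octa‑2,6‑dien‑1‑yl N,N‑di(propan‑2‑yl)carbamate | CC(C)N(C(C)C)C(=O)OC/C(CC=C)=C(/C)CCC=C(C)C | intermediate
8 | 3‑bromo‑2‑methylprop‑1‑ene | CC(=C)CBr | starting material
9 | (1S,2Z)‑1‑lithio‑3,7‑dimethyl‑2‑(prop‑2‑en‑1‑yl)octa‑2,6‑dien‑1‑yl N,N‑di(propan‑2‑yl)carbamate as its (−)‑sparteine complex (ligand not drawn) | CC(C)N(C(C)C)C(=O)O[C@@H]([Li])/C(CC=C)=C(/C)CCC=C(C)C | intermediate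
10 | (4R,5Z)‑2,6,10‑trimethyl‑5‑(prop‑2‑en‑1‑yl)undeca‑1,5,9‑trien‑4‑yl N,N‑di(propan‑2‑yl)carbamate | CC(C)N(C(C)C)C(=O)O[C@H](CC(C)=C)/C(CC=C)=C(/C)CCC=C(C)C | intermediate
11 | (4R,4aR,6R,8aR)‑6‑bromo‑5,5,8a‑trimethyl‑4‑(2‑methylprop‑2‑en‑1‑yl)‑4a‑(prop‑2‑en‑1‑yl)‑N,N‑di(propan‑2‑yl)hexahydro‑4H‑1,3‑benzodioxin‑2‑iminium succinimidate | CC(C)[N+](C(C)C)=C1O[C@H](CC(C)=C)[C@@]2(CC=C)C(C)(C)[C@H](Br)CC[C@@]2(C)O1.O=C1CCC(=O)[N-]1 | intermediate
12 | (4R,4aR,6R,8aR)‑6‑bromo‑5,5,8a‑trimethyl‑4‑(2‑methylprop‑2‑en‑1‑yl)‑4a‑(prop‑2‑en‑1‑yl)hexahydro‑4H‑1,3‑benzodioxin‑2‑one | O=C1O[C@H](CC(C)=C)[C@@]2(CC=C)C(C)(C)[C@H](Br)CC[C@@]2(C)O1 | intermediate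
13 | (1R,2R,4R)‑4‑bromo‑2‑[(1R)‑1‑hydroxy‑3‑methylbut‑3‑en‑1‑yl]‑1,3,3‑trimethyl‑2‑(prop‑2‑en‑1‑yl)cyclohexan‑1‑ol | O[C@H](CC(C)=C)[C@@]1(CC=C)C(C)(C)[C@H](Br)CC[C@@]1(C)O | intermediate
14 | (1R,6R,7R,10R)‑10‑bromo‑3,7,11,11‑tetramethylspiro[5.5]undec‑3‑ene‑1,7‑diol | O[C@@H]1CC(C)=CC[C@@]12C(C)(C)[C@H](Br)CC[C@@]2(C)O | intermediate
15 | chloro(isopropoxy)titanium 1,7‑diolate of 14 (six‑membered chelate) | CC(C)O[Ti]1(Cl)O[C@@H]2CC(C)=CC[C@@]23C(C)(C)[C@H](Br)CC[C@@]3(C)O1 | intermediate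
16 | (1R,3S,4S,6R,7R,10R)‑4,10‑dibromo‑3‑chloro‑3,7,11,11‑tetramethylspiro[5.5]undecane‑1,7‑diol | O[C@@H]1C[C@](C)(Cl)[C@@H](Br)C[C@@]12C(C)(C)[C@H](Br)CC[C@@]2(C)O | intermediate
17 | (1R,3S,4S,6R,7R,10R)‑4,10‑dibromo‑3‑chloro‑7‑hydroxy‑3,7,11,11‑tetramethylspiro[5.5]undecan‑1‑yl acetate | CC(=O)O[C@@H]1C[C@](C)(Cl)[C@@H](Br)C[C@@]12C(C)(C)[C@H](Br)CC[C@@]2(C)O | target

**Totals**
Total step count: 9. Longest linear sequence: 9 steps (from 1; 3 and 8 enter as commercial inputs).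

**Three steps most likely to fail, each with a fallback**

Step 8 (directed bromochlorination). The tertiary hydroxyl may close a bromo ether, or the halogens may add from the wrong face. The fallback sets out from 14 and makes use of that ether. NBS in CH2Cl2 at 0 °C lets the C7 oxygen add to C3 from its own face and bromine to C4 anti, giving (1R,3S,4S,6R,7R,10R)‑4,10‑dibromo‑3,7‑epoxy‑3,7,11,11‑tetramethylspiro[5.5]undecan‑1‑ol F5. TiCl4 at −78 °C then reopens the tertiary C3–O bond with anchimeric help from the anti bromine, and chloride returns to C3 with net retention. This comes back to the route at 16.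

Step 6 (bromonium cyclization). Br+ may attack the tetrasubstituted olefin instead (giving a bromo carbonate), or the mismatched bromonium may cyclize. The fallback sets out from 10 and generates the bromonium stereospecifically. Shi epoxidation (fructose‑derived ketone catalyst, KHSO5) of the unhindered 9,10‑olefin gives (4R,5Z)‑8‑[(2S)‑3,3‑dimethyloxiran‑2‑yl]‑2,6‑dimethyl‑5‑(prop‑2‑en‑1‑yl)octa‑1,5‑dien‑4‑yl N,N‑di(propan‑2‑yl)carbamate F3. Li2NiBr4 opens it at the secondary carbon with inversion to (4R,5Z,9R)‑9‑bromo‑10‑hydroxy‑2,6,10‑trimethyl‑5‑(prop‑2‑en‑1‑yl)undeca‑1,5‑dien‑4‑yl N,N‑di(propan‑2‑yl)carbamate F4. Ionization of the tertiary alcohol in HFIP with catalytic TfOH gives the one bromonium ion (bromine participation); cyclization and the same hydrolysis and methanolysis come back to the route at 13.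

Step 5 (asymmetric lithiation and alkylation). The enantiomer ratio may be modest or some γ‑attack may occur. The fallback sets out from 6 and uses a reagent‑controlled allylboration instead. MnO2 oxidation gives (2Z)‑3,7‑dimethyl‑2‑(prop‑2‑en‑1‑yl)octa‑2,6‑dienal F1. The antipode of B‑(2‑methylallyl)diisopinocampheylborane that gives the 4R alcohol then yields (4R,5Z)‑2,6,10‑trimethyl‑5‑(prop‑2‑en‑1‑yl)undeca‑1,5,9‑trien‑4‑ol F2. Carbamoylation (i‑Pr2NCOCl, Et3N, DMAP) comes back to the route at 10.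

**Further compounds**
F1 | step 5 | (2Z)‑3,7‑dimethyl‑2‑(prop‑2‑en‑1‑yl)octa‑2,6‑dienal | O=C/C(CC=C)=C(/C)CCC=C(C)C
F2 | step 5 | (4R,5Z)‑2,6,10‑trimethyl‑5‑(prop‑2‑en‑1‑yl)undeca‑1,5,9‑trien‑4‑ol | O[C@H](CC(C)=C)/C(CC=C)=C(/C)CCC=C(C)C
F3 | step 6 | (4R,5Z)‑8‑[(2S)‑3,3‑dimethyloxiran‑2‑yl]‑2,6‑dimethyl‑5‑(prop‑2‑en‑1‑yl)octa‑1,5‑dien‑4‑yl N,N‑di(propan‑2‑yl)carbamate | CC(C)N(C(C)C)C(=O)O[C@H](CC(C)=C)/C(CC=C)=C(/C)CC[C@@H]1OC1(C)C
F4 | step 6 | (4R,5Z,9R)‑9‑bromo‑10‑hydroxy‑2,6,10‑trimethyl‑5‑(prop‑2‑en‑1‑yl)undeca‑1,5‑dien‑4‑yl N,N‑di(propan‑2‑yl)carbamate | CC(C)N(C(C)C)C(=O)O[C@H](CC(C)=C)/C(CC=C)=C(/C)CC[C@@H](Br)C(C)(C)O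
F5 | step 8 | (1R,3S,4S,6R,7R,10R)‑4,10‑dibromo‑3,7‑epoxy‑3,7,11,11‑tetramethylspiro[5.5]undecan‑1‑ol | O[C@@H]1C[C@@]3(C)[C@@H](Br)C[C@@]12C(C)(C)[C@H](Br)CC[C@@]2(C)O3
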